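**Plan**
- Retrosynthesis: the bond between the imidazol-5-ylmethyl CH2 and the quinone ring carbon is cut first (a heterobenzylic radical from an acetic acid plus a C–H of 2,3-dimethoxy-1,4-benzoquinone). Next the exocyclic N–C4 bond of the dehydrohydantoin is cut (1-methylparabanic acid), then N1–C2 and N3–C4 of the imidazole (cyanamide plus an α-methylamino ketone), then the ketone C–CH2Ar bond (Weinreb amide plus 4-methoxybenzyl Grignard), back to N-methylaspartic acid.
- Enabling feature: C5 and C6 of the quinone ring are homotopic, unsubstituted enedione carbons, so radical addition raises no regiochemical question. The CH2 on imidazole C5 carries a radical stabilised by the imidazole C4=C5–N1 π-system. The aspartate β-carboxyl is the activating group and leaves as CO2.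
- Forward order: aspartate chain, ketone, 2-aminoimidazole ring closed (step 4), preformed methylhydantoin ring attached (step 5), acid unmasked (step 6), then the preformed quinone ring (from 2,3-dimethoxyphenol) joined last at its final oxidation level. No arene-to-quinone oxidation is needed in the presence of the heterocycles.
- Stereochemistry: the target has no stereocentre. The (S) centre of the aspartate is carried only as far as the aminoketone and is erased when the imidazole aromatises.

Key step: step 8

Assumption: Z-N-Me-Asp(OtBu)-OH (free acid liberated from the catalogue dicyclohexylammonium salt), 4-methoxybenzylmagnesium chloride (THF solution) and 1-methylparabanic acid are taken as purchased.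

**Step 1**
Reactants: 1 N-benzyloxycarbonyl-N-methyl-L-aspartic acid 4-tert-butyl ester
Product: 3 Weinreb amide tert-butyl (3S)-3-[benzyloxycarbonyl(methyl)amino]-4-[methoxy(methyl)amino]-4-oxobutanoate, via acyl imidazolide 2 (not isolated)
Conditions: CDI (1.1 equiv), CH2Cl2, rt, 1 h; then MeNHOMe·HCl (1.3 equiv), rt
Reagents that add atoms: N,O-dimethylhydroxylamine hydrochloride, CNOC.Cl; 1,1'-carbonyldiimidazole, O=C(n1ccnc1)n1ccnc1 (imidazolyl group of 2 only)
Why: CDI activation gives the acyl imidazolide, which is aminolysed by N,O-dimethylhydroxylamine (Weinreb amide formation); the tertiary carbamate nitrogen cannot form an oxazolone and the tert-butyl ester is untouched.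

**Step 2**
Reactants: 3 Weinreb amide; 4 4-methoxybenzylmagnesium chloride
Product: 5 tert-butyl (3S)-3-[benzyloxycarbonyl(methyl)amino]-5-(4-methoxyphenyl)-4-oxopentanoate
Conditions: 4 (1.4 equiv, THF solution), THF, −78 → −20 °C; aq NH4Cl
Reagents that add atoms: none
Why: Weinreb ketone synthesis, in which the benzylic Grignard reagent adds once to the N-methoxy-N-methylamide to give a magnesium chelate that collapses only on quench, while the hindered tert-butyl ester and the tertiary carbamate should be left alone at low temperature.

**Step 3**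
Reactants: 5 Cbz-protected aminoketone
Product: 6 tert-butyl (3S)-5-(4-methoxyphenyl)-3-(methylamino)-4-oxopentanoate hydrochloride
Conditions: H2 (1 atm), 10% Pd/C, HCl (1.0 equiv, 4 M in dioxane), EtOAc/MeOH, rt
Reagents that add atoms: hydrogen chloride, Cl
Why: Hydrogenolysis of the benzyl carbamate with loss of toluene and CO2, the one equivalent of HCl trapping the α-(methylamino) ketone as its salt so that it cannot self-condense; the dialkyl ketone, tert-butyl ester and aryl methyl ether are inert to Pd/H2 under these conditions.

**Step 4**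
Reactants: 6 aminoketone hydrochloride; 7 cyanamide
Product: 9 tert-butyl 2-[2-amino-4-(4-methoxybenzyl)-1-methyl-1H-imidazol-5-yl]acetate, via guanidine 8 (not isolated)
Conditions: NH2CN (5 equiv), H2O/EtOH 1:1, pH 4.5, 90 °C; then aq NaOH to pH 10, extraction
Reagents that add atoms: none
Why: Classical 2-aminoimidazole synthesis by cyclocondensation of an α-amino ketone with cyanamide, in which the secondary amine adds to the nitrile carbon to give guanidine 8, whose NH2 condenses with the ketone and dehydration with tautomerisation aromatises the ring, placing N-methyl next to the carbon bearing CH2CO2tBu (C5) and erasing the stereocentre.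

**Step 5**
Reactants: 9 2-aminoimidazole ester; 10 1-methylparabanic acid (1-methylimidazolidine-2,4,5-trione)
Product: 12 tert-butyl 2-[4-(4-methoxybenzyl)-1-methyl-2-[(1-methyl-2,5-dioxo-2,5-dihydro-1H-imidazol-4-yl)amino]-1H-imidazol-5-yl]acetate, via O-silyl imidate 11 (not isolated)
Conditions: 10 (1.5 equiv), BSA (3 equiv), MeCN, 80 °C, 1 h; then 9, toluene, 100 °C; MeOH quench
Reagents that add atoms: N,O-bis(trimethylsilyl)acetamide, CC(=N[Si](C)(C)C)O[Si](C)(C)C (trimethylsilyl group of 11 only)
Why: Silyl-mediated condensation of a 2-aminoimidazole with 1-methylparabanic acid (the standard naamine-to-naamidine conversion), in which BSA turns the N3–H/C4=O imide unit into O-silyl imidate 11 and the exocyclic amino group displaces silanolate at C4 by addition–elimination to give the cyclic N-acylamidine.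

**Step 6**
Reactants: 12 tert-butyl ester
Product: 13 2-[4-(4-methoxybenzyl)-1-methyl-2-[(1-methyl-2,5-dioxo-2,5-dihydro-1H-imidazol-4-yl)amino]-1H-imidazol-5-yl]acetic acid
Conditions: TFA/CH2Cl2 1:3, 0 °C → rt; evaporation, toluene azeotrope
Reagents that add atoms: none
Why: Acidolysis of the tert-butyl ester with loss of 2-methylpropene; the aryl methyl ether, the N-acylamidine and the imidazole should be stable to anhydrous TFA.

**Step 7**
Reactants: 14 2,3-dimethoxyphenol
Product: 15 2,3-dimethoxy-1,4-benzoquinone
Conditions: Fremy's salt (2.2 equiv), KH2PO4 buffer, H2O/acetone, 0 °C → rt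
Reagents that add atoms: potassium nitrosodisulfonate (Fremy's salt), [K+].[K+].[O]N(S(=O)(=O)[O-])S(=O)(=O)[O-]
Why: Teuber oxidation, in which one nitroxyl radical abstracts the phenolic hydrogen and a second adds at the free para position (C4), loss of imidodisulfonate then giving the para-quinone.

**Step 8**
Reactants: 13 imidazol-5-ylacetic acid; 15 2,3-dimethoxy-1,4-benzoquinone
Product: 16 naamidine F
Conditions: 15 (3 equiv), AgNO3 (0.5 equiv), (NH4)2S2O8 (1.5 equiv, added slowly), MeCN/H2O 1:1, 65 °C
Reagents that add atoms: none
Why: Peroxydisulfate oxidises Ag(I) to Ag(II), which oxidises the carboxylate of 13; loss of CO2 gives the imidazol-5-ylmethyl radical, stabilised by the imidazole C4=C5–N1 π-system, which adds to C5 of quinone 15, and the resulting semiquinone-type radical is oxidised and deprotonated back to the quinone level. The closest known reaction type is the silver/persulfate decarboxylative alkylation of 1,4-quinones with arylacetic acids (Jacobsen–Torssell/Kochi–Anderson reaction), which is established for 2,3-dimethoxy-5-methylbenzoquinone. No ring is closed and no stereocentre is formed. Regiochemistry is not in question because C5 and C6 of 15 are homotopic, and mono- over bis-alkylation should be secured by the three-fold excess of 15 and by the lower reactivity of the remaining C6–H of the product, which sits on a more hindered and more electron-rich double bond. Chemoselectivity for the carboxylate over the anisole ring and the heterocycle rests on inner-sphere oxidation of the silver carboxylate and on deactivation of the 2-aminoimidazole by the N-acylamidine and by protonation in the acid generated, which is why the dehydrohydantoin is installed before this step and why the quinone never meets a free, nucleophilic amino group.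

**Compound list**
1 | N-benzyloxycarbonyl-N-methyl-L-aspartic acid 4-tert-butyl ester, (2S)-2-[benzyloxycarbonyl(methyl)amino]-4-tert-butoxy-4-oxobutanoic acid | CN(C(=O)OCc1ccccc1)[C@@H](CC(=O)OC(C)(C)C)C(=O)O | starting material
2 | acyl imidazolide of 1, tert-butyl (3S)-3-[benzyloxycarbonyl(methyl)amino]-4-(imidazol-1-yl)-4-oxobutanoate | CN(C(=O)OCc1ccccc1)[C@@H](CC(=O)OC(C)(C)C)C(=O)n1ccnc1 | intermediate (not isolated)
3 | Weinreb amide, tert-butyl (3S)-3-[benzyloxycarbonyl(methyl)amino]-4-[methoxy(methyl)amino]-4-oxobutanoate | CN(C(=O)OCc1ccccc1)[C@@H](CC(=O)OC(C)(C)C)C(=O)N(C)OC | intermediate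
4 | 4-methoxybenzylmagnesium chloride | COc1ccc(C[Mg]Cl)cc1 | starting material
5 | tert-butyl (3S)-3-[benzyloxycarbonyl(methyl)amino]-5-(4-methoxyphenyl)-4-oxopentanoate | CN(C(=O)OCc1ccccc1)[C@@H](CC(=O)OC(C)(C)C)C(=O)Cc1ccc(OC)cc1 | intermediate
6 | tert-butyl (3S)-5-(4-methoxyphenyl)-3-(methylamino)-4-oxopentanoate hydrochloride | Cl.CN[C@@H](CC(=O)OC(C)(C)C)C(=O)Cc1ccc(OC)cc1 | intermediate
7 | cyanamide | NC#N | starting material
8 | guanidine, tert-butyl (3S)-3-[carbamimidoyl(methyl)amino]-5-(4-methoxyphenyl)-4-oxopentanoate (configuration nominal and without consequence) | CN(C(=N)N)[C@@H](CC(=O)OC(C)(C)C)C(=O)Cc1ccc(OC)cc1 | intermediate (not isolated)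
9 | tert-butyl 2-[2-amino-4-(4-methoxybenzyl)-1-methyl-1H-imidazol-5-yl]acetate | CC(C)(C)OC(=O)Cc1c(Cc2ccc(OC)cc2)nc(N)n1C | intermediate
10 | 1-methylparabanic acid (1-methylimidazolidine-2,4,5-trione) | CN1C(=O)NC(=O)C1=O | starting material
11 | O-silyl imidate, 1-methyl-4-(trimethylsilyloxy)-1H-imidazole-2,5-dione | CN1C(=O)N=C(O[Si](C)(C)C)C1=O | intermediate (not isolated)
12 | tert-butyl 2-[4-(4-methoxybenzyl)-1-methyl-2-[(1-methyl-2,5-dioxo-2,5-dihydro-1H-imidazol-4-yl)amino]-1H-imidazol-5-yl]acetate | CC(C)(C)OC(=O)Cc1c(Cc2ccc(OC)cc2)nc(NC2=NC(=O)N(C)C2=O)n1C | intermediate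
13 | 2-[4-(4-methoxybenzyl)-1-methyl-2-[(1-methyl-2,5-dioxo-2,5-dihydro-1H-imidazol-4-yl)amino]-1H-imidazol-5-yl]acetic acid | OC(=O)Cc1c(Cc2ccc(OC)cc2)nc(NC2=NC(=O)N(C)C2=O)n1C | intermediate
14 | 2,3-dimethoxyphenol | COc1cccc(O)c1OC | starting material
15 | 2,3-dimethoxy-1,4-benzoquinone | COC1=C(OC)C(=O)C=CC1=O | intermediate
16 | naamidine F, 2,3-dimethoxy-5-{[4-(4-methoxybenzyl)-1-methyl-2-[(1-methyl-2,5-dioxo-2,5-dihydro-1H-imidazol-4-yl)amino]-1H-imidazol-5-yl]methyl}cyclohexa-2,5-diene-1,4-dione | COC1=C(OC)C(=O)C(Cc2c(Cc3ccc(OC)cc3)nc(NC3=NC(=O)N(C)C3=O)n2C)=CC1=O | target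

**Step count and risks**
Total step count: 8. Longest linear sequence: 7 (steps 1–6 and 8).

Steps most likely to fail:

1. Step 8. The heterobenzylic radical may be over-oxidised to the cation and captured by water, silver may be sequestered by the imidazole nitrogen so that decarboxylation stalls, the anisole ring may be degraded oxidatively, and a second alkylation may occur. The fallback replaces radical C–H alkylation of the quinone by a cross-coupling to an arene followed by oxidation. It sets out from acid 13. Esterification with N-hydroxyphthalimide (DIC, cat. DMAP, CH2Cl2) would give the redox-active N-hydroxyphthalimide ester F1. (2,3,4,5-Tetramethoxyphenyl)zinc chloride F2 would be prepared from commercial 1,2,3,4-tetramethoxybenzene (n-BuLi/TMEDA, then ZnCl2) and coupled with F1 under nickel catalysis (NiCl2·glyme, 4,4'-di-tert-butyl-2,2'-bipyridine, THF/DMF, rt; decarboxylative arylation) to give the tetramethoxybenzyl imidazole F3. Oxidative demethylation of the para-related methoxy groups with ceric ammonium nitrate (MeCN/H2O, 0 °C) would then return to the route at 16.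

2. Step 2. The Grignard reagent may attack the tert-butyl ester in competition, may simply enolise the substrate so that the amide is recovered, or may be lost to Wurtz homocoupling. The fallback replaces organomagnesium addition by a palladium-catalysed acyl cross-coupling. It sets out from acid 1. Thioesterification with ethanethiol (EDC·HCl, DMAP, CH2Cl2) would give the S-ethyl thioester F4. 4-Methoxybenzylzinc chloride F5 (from 4-methoxybenzyl chloride and zinc dust, THF) would be coupled with F4 under Fukuyama conditions (PdCl2(PPh3)2, THF/toluene, rt), the organozinc being inert to ester and carbamate, and the sequence returns to the route at ketone 5.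

3. Step 4. The tert-butyl ester may hydrolyse in the hot aqueous acid, the free aminoketone may self-condense, or methylamine may be lost by retro-Michael elimination before guanylation occurs. The fallback separates guanylation from ring closure and avoids hot aqueous medium. It sets out from aminoketone hydrochloride 6. Guanylation with commercial N,N'-bis(benzyloxycarbonyl)-N''-triflylguanidine (Et3N, CH2Cl2, rt) would give the bis-Cbz guanidine F6. Hydrogenolysis (H2, Pd/C, MeOH) would release guanidine 8, which should cyclodehydrate on warming with AcOH, returning to the route at 9.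

**Further compounds**
F1 | step 8 | N-hydroxyphthalimide ester of acid 13, 1,3-dioxoisoindolin-2-yl 2-[4-(4-methoxybenzyl)-1-methyl-2-[(1-methyl-2,5-dioxo-2,5-dihydro-1H-imidazol-4-yl)amino]-1H-imidazol-5-yl]acetate | O=C(Cc1c(Cc2ccc(OC)cc2)nc(NC2=NC(=O)N(C)C2=O)n1C)ON1C(=O)c2ccccc2C1=O
F2 | step 8 | (2,3,4,5-tetramethoxyphenyl)zinc chloride | COc1cc([Zn]Cl)c(OC)c(OC)c1OC
F3 | step 8 | 4-{[4-(4-methoxybenzyl)-1-methyl-5-(2,3,4,5-tetramethoxybenzyl)-1H-imidazol-2-yl]amino}-1-methyl-1H-imidazole-2,5-dione | COc1cc(Cc2c(Cc3ccc(OC)cc3)nc(NC3=NC(=O)N(C)C3=O)n2C)c(OC)c(OC)c1OC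
F4 | step 2 | S-ethyl thioester of 1, tert-butyl (3S)-3-[benzyloxycarbonyl(methyl)amino]-4-(ethylsulfanyl)-4-oxobutanoate | CN(C(=O)OCc1ccccc1)[C@@H](CC(=O)OC(C)(C)C)C(=O)SCC
F5 | step 2 | 4-methoxybenzylzinc chloride | COc1ccc(C[Zn]Cl)cc1
F6 | step 4 | bis-Cbz guanidine, tert-butyl (3S)-3-{[N,N'-bis(benzyloxycarbonyl)carbamimidoyl](methyl)amino}-5-(4-methoxyphenyl)-4-oxopentanoate | CN(C(=NC(=O)OCc1ccccc1)NC(=O)OCc1ccccc1)[C@@H](CC(=O)OC(C)(C)C)C(=O)Cc1ccc(OC)cc1
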